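**Retrosynthetic overview**
- The enal comes last from a C3 ketone (isopropenyl carbinol, 1,3-oxidative transposition). The triene comes from a Suzuki coupling at C13–C14 and a boryl-olefination of a lactol at C12. The C9–C11 bond comes from a carbene C–H insertion tethered through the C10 oxygen.
- The hydroxypropyl arm comes from a γ-lactone C10–O–C2a(=O)–C2 by lactol olefination. The lactone comes from a cyclobutanone by Baeyer–Villiger oxidation, and the cyclobutanone from a methylenecyclobutane.
- Feature used: on ring B the first arm carbon C2a (on C2) and the ring-A carbinol carbon C10 (on spiro C1) are cis. A four-membered ring C1–C2–C2a–C10 can therefore hold both and later be opened by oxygen insertion into C10–C2a.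
- Key disconnection: C1–C10 and C2–C2a by intramolecular enone–allene [2+2] photocycloaddition. Ring order: ring B (from 3-ethoxycyclohexenone), then ring A plus cyclobutane in one step, then the cyclobutane is opened.
- The photo-precursor comes from 3-ethoxycyclohex-2-enone (methylation, asymmetric hydroxylation, dienyl Grignard addition with enone transposition).

Key step: step 5

Atom labels (not IUPAC locants): C1 spiro carbon; C2–C6 the other ring-B carbons (C2 arm, C3 enal carbon, C6 methyl carbinol); C7–C10 the other ring-A carbons (C9 triene, C10 hydroxyl); C2a first arm carbon; C11 the carbon on C9 (bears =CH2), C12=C13 the E-alkene, C14=C15 the trisubstituted alkene. "Lower face" of ring B is the face that carries C10.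

Assumption: the sense of induction of the camphor-derived oxaziridine on the enolate of step 2 is not established for this substrate; the enantiomer used is taken to be the one that delivers (S)-5, both being commercially available.

**Step 1**
Reactants: 1 3-ethoxycyclohex-2-en-1-one
Product: 3 3-ethoxy-6-methylcyclohex-2-en-1-one (racemic), via lithium dienolate 2 (not isolated)
Conditions: LiN(i-Pr)2, THF, −78 °C; CH3I, −78 → 0 °C
Reagents that add atoms: iodomethane, CI
Why: Kinetic α′-deprotonation of the vinylogous ester and SN2 methylation is the standard opening of a Stork–Danheiser sequence; the new centre is racemic and is erased by enolisation in step 2.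

**Step 2**
Reactants: 3 3-ethoxy-6-methylcyclohex-2-en-1-one
Product: 5 (S)-3-ethoxy-6-hydroxy-6-methylcyclohex-2-en-1-one, via sodium enolate 4 (not isolated)
Conditions: NaN(SiMe3)2, THF, −78 °C; [(8,8-dichlorocamphoryl)sulfonyl]oxaziridine (from camphorsulfonic acid) of the appropriate handedness for (S)-5, −78 °C; aq. NH4Cl
Reagents that add atoms: [(8,8-dichlorocamphoryl)sulfonyl]oxaziridine (hand not drawn), CC1(C)C2CCC13CS(=O)(=O)N4OC34C2(Cl)Cl
Why: Asymmetric enolate hydroxylation by oxygen transfer from an enantiopure N-sulfonyloxaziridine to the tetrasubstituted sodium enolate sets the tertiary carbinol C6 by reagent control, and the enantiomeric purity would be raised by recrystallisation if needed.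

**Step 3**
Reactants: 6 5-chloropent-1-yne; 7 formaldehyde (as paraformaldehyde)
Product: 9 6-chlorohexa-1,2-diene, via Mannich base 8 (not isolated)
Conditions: (CH2O)n, CuBr (0.3 equiv), i-Pr2NH, 1,4-dioxane, reflux
Reagents that add atoms: none
Why: Crabbé homologation: the copper-catalysed Mannich reaction gives the propargylic amine, which transfers hydride from an N-isopropyl C–H to the alkyne and expels the imine to leave the terminal allene, the primary chloride being inert to the hindered amine.

**Step 4**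
Reactants: 5 (S)-3-ethoxy-6-hydroxy-6-methylcyclohex-2-en-1-one; 9 6-chlorohexa-1,2-diene
Product: 12 (S)-4-hydroxy-4-methyl-3-(hexa-4,5-dien-1-yl)cyclohex-2-en-1-one, via Grignard reagent 10 (not isolated), via carbinol adduct 11 (not isolated)
Conditions: 9, Mg, THF, reflux; then 5 (0.4 equiv relative to 10), THF, −20 → 20 °C; 1 M HCl, 0 °C
Reagents that add atoms: water, O
Why: Stork–Danheiser transposition: one equivalent of the Grignard reagent deprotonates the tertiary hydroxyl, a second adds 1,2 to the vinylogous ester carbonyl, and dilute acid ionises the tertiary allylic alcohol and hydrolyses the enol ether to the transposed enone without touching C6 or the allene.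

**Step 5**
Reactants: 12 (S)-4-hydroxy-4-methyl-3-(hexa-4,5-dien-1-yl)cyclohex-2-en-1-one
Product: 13 tricyclic photoadduct 11-hydroxy-11-methyl-6-methylidenetricyclo[5.4.0.0^{1,5}]undecan-8-one (C3 ketone; C6 carbinol; C2a=CH2; configuration as in the SMILES)
Conditions: hν (λ ≥ 350 nm, uranium-glass filter), degassed CH2Cl2 (5 mM), 15 °C
Reagents that add atoms: none
Why: n→π* excitation and intersystem crossing give the triplet enone, whose β-carbon C1 bonds to the proximal allene carbon C10, and the triplet 1,4-biradical (α-keto radical at C2, vinyl radical at C2a) closes the C2–C2a bond after spin inversion. The closest known reaction is the intramolecular enone–allene [2+2] photocycloaddition of 3-(hexa-4,5-dienyl)cyclohex-2-enones, which gives the straight methylenecyclobutane adducts. Ring A closes by a five-membered (1,5, exo) closure at C1–C10 and the cyclobutane by four-membered radical recombination at C2–C2a. C1 is controlled by C6: in the half-chair the methyl group is pseudoaxial to avoid eclipsing the C1 chain, so the tether should bond on the opposite face, syn to the hydroxyl, and C2 and C10 follow from C1 because the four-membered ring can only be cis-fused to rings A and B. The step needs 1,5- over 1,6-closure, which the three-carbon tether secures, and face selectivity, which C6 secures, while the long-wavelength cut-off keeps the β,γ-unsaturated ketone product from absorbing.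

**Step 6**
Reactants: 13 tricyclic photoadduct
Product: 14 C6 triethylsilyl ether of 13
Conditions: Et3SiOTf, 2,6-lutidine, CH2Cl2, −78 → 0 °C
Reagents that add atoms: triethylsilyl trifluoromethanesulfonate, CC[Si](CC)(CC)OS(=O)(=O)C(F)(F)F
Why: Silyl triflate silylation of the hindered tertiary alcohol is faster than enol silylation of the ketone with the weak base 2,6-lutidine, and the ether later prevents O–H insertion and acyl transfer at C6.

**Step 7**
Reactants: 14 C6 triethylsilyl ether
Product: 15 C3 ethylene ketal (1,3-dioxolane) of 14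
Conditions: (Me3SiOCH2)2, Me3SiOTf (5 mol %), CH2Cl2, −78 → −20 °C
Reagents that add atoms: 1,2-bis(trimethylsilyloxy)ethane, C[Si](C)(C)OCCO[Si](C)(C)C
Why: Aprotic dioxolanation under silyl triflate catalysis, driven by formation of the disiloxane, masks C3 without ionising the methylenecyclobutane, so that the cyclobutanone of step 8 is not a 1,3-diketone open to retro-Claisen cleavage.

**Step 8**
Reactants: 15 C3 ketal
Product: 17 cyclobutanone (C2a ketone; C3 dioxolane; C6 silyl ether), via ozonide 16 (not isolated)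
Conditions: O3, CH2Cl2, −78 °C; PPh3, −78 → 20 °C
Reagents that add atoms: ozone, [O-][O+]=O
Why: Ozonolysis (Criegee mechanism) of the only alkene and reduction of the ozonide gives the cyclobutanone without touching a stereocentre.

**Step 9**
Reactants: 17 cyclobutanone
Product: 18 γ-lactone C10–O–C2a(=O)–C2 on the spiro[4.5]decane core
Conditions: m-CPBA, NaHCO3, CH2Cl2, 0 °C
Reagents that add atoms: 3-chloroperoxybenzoic acid, OOC(=O)c1cccc(Cl)c1
Why: Baeyer–Villiger oxidation is fast for the strained ketone and should move C10 rather than C2, because C2 carries the inductively withdrawing ketal carbon; C10 migrates with retention, so the C10–O bond keeps the cis relation to C2a that the cyclobutane fixed.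

**Step 10**
Reactants: 18 γ-lactone
Product: 19 lactol (C2a hemiacetal; anomers)
Conditions: i-Bu2AlH (1.1 equiv), CH2Cl2, −78 °C; Rochelle salt
Reagents that add atoms: none
Why: Partial reduction of a γ-lactone by i-Bu2AlH stops at the tetrahedral aluminate at −78 °C and gives the lactol, whose anomeric mixture is inconsequential.

**Step 11**
Reactants: 19 lactol
Product: 20 hydroxy enoate (C2 bears (E)-CH=CH–CO2Et; C10 hydroxyl free)
Conditions: Ph3P=CHCO2Et, PhCO2H (cat.), toluene, 90 °C
Reagents that add atoms: ethyl (triphenylphosphoranylidene)acetate, CCOC(=O)C=P(c1ccccc1)(c1ccccc1)c1ccccc1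
Why: Wittig olefination of the ring-opened hydroxy aldehyde with a stabilised ylide frees the C10 hydroxyl and gives the E-enoate; under these base-free conditions oxa-Michael reclosure of the hindered C10 hydroxyl and epimerisation at C2 should be slow.

**Step 12**
Reactants: 20 hydroxy enoate
Product: 21 saturated ester (C2 bears CH2CH2CO2Et)
Conditions: H2 (1 atm), Pd/C, EtOAc, 20 °C
Reagents that add atoms: none
Why: Heterogeneous hydrogenation of the disubstituted enoate double bond leaves the ketal and the silyl ether untouched.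

**Step 13**
Reactants: 21 saturated ester
Product: 22 diol (C2 bears the 3-hydroxypropyl arm; C10 hydroxyl)
Conditions: LiAlH4, THF, 0 °C
Reagents that add atoms: none
Why: Hydride reduction of the ester to the primary alcohol completes the three-carbon arm.

**Step 14**
Reactants: 22 diol
Product: 23 arm tert-butyldiphenylsilyl ether (C10 hydroxyl free)
Conditions: t-BuPh2SiCl, imidazole, CH2Cl2, 0 °C
Reagents that add atoms: tert-butyl(chloro)diphenylsilane, CC(C)(C)[Si](Cl)(c1ccccc1)c1ccccc1
Why: The bulky chlorosilane silylates the primary alcohol selectively over the neopentyl-type secondary C10 hydroxyl.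

**Step 15**
Reactants: 23 arm silyl ether
Product: 24 C10 2-(diethoxyphosphoryl)acetate
Conditions: (EtO)2P(O)CH2CO2H, N,N′-dicyclohexylcarbodiimide, DMAP (cat.), CH2Cl2, 0 → 20 °C
Reagents that add atoms: 2-(diethoxyphosphoryl)acetic acid, OC(=O)CP(=O)(OCC)OCC
Why: Steglich esterification acylates the only free hydroxyl, the secondary one at C10.

**Step 16**
Reactants: 24 phosphonoacetate
Product: 25 C10 2-diazo-2-(diethoxyphosphoryl)acetate
Conditions: 4-acetamidobenzenesulfonyl azide, DBU, MeCN, 0 → 20 °C
Reagents that add atoms: 4-acetamidobenzenesulfonyl azide, CC(=O)Nc1ccc(cc1)S(=O)(=O)N=[N+]=[N-]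
Why: Regitz diazo transfer to the doubly activated methylene gives the acceptor/acceptor diazo ester.

**Step 17**
Reactants: 25 diazo phosphonoacetate
Product: 26 cis-fused α-(diethoxyphosphoryl)-γ-lactone C10–O–C12(=O)–C11H[P(O)(OEt)2]–C9
Conditions: Rh2(O2CC7H15)4 (dirhodium tetraoctanoate, 2 mol %), CH2Cl2, 40 °C, slow addition
Reagents that add atoms: none
Why: Dirhodium carbene C–H insertion prefers the 1,5 mode, C1 has no hydrogen, and only the C9–H bond cis to the ester oxygen can be reached, so the C9–C11 bond should form with retention cis to C10–O in a cis-fused γ-lactone, while the phosphonate carbon forms as epimers and becomes sp2 in step 20.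

**Step 18**
Reactants: 26 phosphono lactone
Product: 27 C3 ketone of 26
Conditions: pyridinium p-toluenesulfonate, acetone/H2O (9:1), 45 °C
Reagents that add atoms: water, O
Why: Mild acid-catalysed hydrolysis of the dioxolane leaves the primary tert-butyldiphenylsilyl ether and the hindered tertiary triethylsilyl ether in place.

**Step 19**
Reactants: 27 C3 ketone
Product: 29 C3 isopropenyl carbinol (C3 configuration not controlled), via lithium phosphonate enolate 28 (not isolated)
Conditions: LiN(SiMe3)2 (1.0 equiv), THF, −78 °C; CH2=C(CH3)MgBr/CeCl3 (3 equiv), −78 → −40 °C; aq. NH4Cl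
Reagents that add atoms: isopropenylmagnesium bromide, CC(=C)[Mg]Br
Why: The acidic phosphonolactone is first turned into its enolate, which is inert to nucleophiles, and the weakly basic organocerium reagent then adds 1,2 to the hindered enolisable ketone without epimerising C2; the new C3 carbinol centre is lost in step 21.

**Step 20**
Reactants: 29 C3 isopropenyl carbinol; 7 formaldehyde (37% aqueous)
Product: 30 α-methylene-γ-lactone (C11=CH2)
Conditions: K2CO3, aq. CH2O, THF, 20 °C
Reagents that add atoms: none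
Why: Horner–Wadsworth–Emmons olefination of the α-phosphono lactone with formaldehyde gives the α-methylene lactone under conditions too mild to affect the tertiary allylic alcohol.

**Step 21**
Reactants: 30 α-methylene lactone
Product: 31 enal (C3=(Z)-C(CH3)CHO; α-methylene lactone retained)
Conditions: pyridinium chlorochromate (C5H5NH)[CrO3Cl], 4 Å molecular sieves, CH2Cl2, 20 °C
Reagents that add atoms: pyridinium chlorochromate, [O-][Cr](=O)(=O)Cl.c1cc[nH+]cc1
Why: Babler–Dauben oxidative transposition: the tertiary chromate ester undergoes a [3,3] shift to the primary allylic chromate, which is oxidised to the enal; the isopropenyl methyl should turn to the less hindered C4 side in the chair transition state and the planar formyl group is also better placed next to the substituted C2, so the Z enal is expected and equilibration remains available.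

**Step 22**
Reactants: 31 enal
Product: 32 lactol (C12 hemiacetal; anomers) with C3=(Z)-C(CH3)CH2OH
Conditions: i-Bu2AlH (4 equiv), CH2Cl2, −78 °C; Rochelle salt
Reagents that add atoms: none
Why: At −78 °C i-Bu2AlH reduces the α-methylene lactone to the lactol and the enal by 1,2-addition to the allylic alcohol, with the alkene geometry kept.

**Step 23**
Reactants: 32 lactol
Product: 33 (E)-dienyl pinacol boronate (C9–C(=CH2)–CH=CH–B(pin); C10 hydroxyl free)
Conditions: CrCl2 (8 equiv), Cl2CHB(pin) (2 equiv), LiI (4 equiv), THF, 20 °C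
Reagents that add atoms: 2-(dichloromethyl)-4,4,5,5-tetramethyl-1,3,2-dioxaborolane, ClC(Cl)B1OC(C)(C)C(C)(C)O1
Why: Takai–Utimoto boryl-olefination: the geminal dichromium reagent adds to the aldehyde form of the lactol and eliminates to the E-alkenyl boronate, and CrCl2 tolerates the free hydroxyls.

**Step 24**
Reactants: 34 prop-2-yn-1-ol; 35 5-bromo-2-methylpent-2-ene
Product: 38 (Z)-3-iodo-2-(4-methylpent-3-en-1-yl)prop-2-en-1-ol, via Grignard reagent 36 (not isolated), via alkenylmagnesium chelate 37 (not isolated)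
Conditions: 35, Mg, THF; then 34 (0.4 equiv), CuI (10 mol %), 0 → 20 °C; then I2, −20 °C
Reagents that add atoms: iodine, II
Why: Copper-catalysed anti-carbomagnesiation of propargyl alcohol puts the alkyl group on C2 and magnesium on C3 cis to the oxygen (five-membered chelate), and iodinolysis with retention gives the Z iodide.

**Step 25**
Reactants: 38 iodo alcohol
Product: 39 (Z)-3-iodo-2-(4-methylpent-3-en-1-yl)prop-2-en-1-yl acetate
Conditions: Ac2O, pyridine, DMAP (cat.), CH2Cl2, 0 °C
Reagents that add atoms: acetic anhydride, CC(=O)OC(C)=O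
Why: Acylation of the primary allylic alcohol installs the acetate before the coupling, so that no late selective acetylation is needed.

**Step 26**
Reactants: 33 dienyl boronate; 39 iodo acetate (1.2 equiv)
Product: 40 coupled triene (side chain complete; C10 hydroxyl; C3=(Z)-C(CH3)CH2OH; both silyl ethers)
Conditions: PdCl2(dppf) (5 mol %), K3PO4, DMF/H2O, 20 °C
Reagents that add atoms: none
Why: Suzuki–Miyaura coupling with retention at both sp2 carbons joins the E-dienyl boronate and the Z iodide to the E,Z-triene; oxidative addition to the alkenyl iodide is much faster than ionisation of the allylic acetate, and the slight excess of iodide keeps zerovalent palladium occupied.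

**Step 27**
Reactants: 40 coupled triene
Product: 41 bis-silyl ether of the target (C3=(Z)-C(CH3)CHO)
Conditions: MnO2 (activated, 20 equiv), CH2Cl2, 20 °C
Reagents that add atoms: none
Why: MnO2 oxidises only the allylic primary alcohol and leaves the saturated secondary C10 hydroxyl, the acetate and the triene.

**Step 28**
Reactants: 41 bis-silyl ether
Product: 42 target CNP0205332.1
Conditions: HF·pyridine, pyridine, THF, 0 → 20 °C
Reagents that add atoms: none
Why: Buffered fluoride cleaves the primary tert-butyldiphenylsilyl and the tertiary triethylsilyl ether and spares the allylic acetate, the enal and the triene.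

**Compound list**
1 | 3-ethoxycyclohex-2-en-1-one | CCOC1=CC(=O)CCC1 | starting material
2 | lithium 5-ethoxycyclohexa-1,5-dien-1-olate | CCOC1=CC([O-])=CCC1.[Li+] | intermediate
3 | 3-ethoxy-6-methylcyclohex-2-en-1-one (racemic) | CCOC1=CC(=O)C(C)CC1 | intermediate
4 | sodium 5-ethoxy-2-methylcyclohexa-1,5-dien-1-olate | CCOC1=CC([O-])=C(C)CC1.[Na+] | intermediate
5 | (S)-3-ethoxy-6-hydroxy-6-methylcyclohex-2-en-1-one | CCOC1=CC(=O)[C@@](C)(O)CC1 | intermediate
6 | 5-chloropent-1-yne | C#CCCCCl | starting material
7 | formaldehyde (paraformaldehyde or aqueous solution) | C=O | starting material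
8 | 6-chloro-N,N-diisopropylhex-2-yn-1-amine | ClCCCC#CCN(C(C)C)C(C)C | intermediate
9 | 6-chlorohexa-1,2-diene | C=C=CCCCCl | intermediate
10 | hexa-4,5-dien-1-ylmagnesium chloride | C=C=CCCC[Mg]Cl | intermediate
11 | (6S)-3-ethoxy-1-(hexa-4,5-dien-1-yl)-6-methylcyclohex-2-ene-1,6-diol (C1 epimers; magnesium alkoxide in the flask) | CCOC1=CC(O)(CCCC=C=C)[C@@](C)(O)CC1 | intermediate
12 | (S)-4-hydroxy-4-methyl-3-(hexa-4,5-dien-1-yl)cyclohex-2-en-1-one | C=C=CCCCC1=CC(=O)CC[C@]1(C)O | intermediate
13 | photoadduct 11-hydroxy-11-methyl-6-methylidenetricyclo[5.4.0.0^{1,5}]undecan-8-one (C3 ketone; C6-OH on the face of C10; C2a=CH2) | C1CC[C@]2([C@H]3C(=O)CC[C@]2(C)O)[C@@H]1C3=C | intermediate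
14 | C6 triethylsilyl ether of 13 | C1CC[C@]2([C@H]3C(=O)CC[C@]2(C)O[Si](CC)(CC)CC)[C@@H]1C3=C | intermediate
15 | C3 ethylene ketal of 14 | C1CC[C@]2([C@H]3C4(OCCO4)CC[C@]2(C)O[Si](CC)(CC)CC)[C@@H]1C3=C | intermediate
16 | ozonide of 15 (spiro-1,2,4-trioxolane at C2a; both configurations at C2a) | C1CC[C@]2([C@H]3C4(OCCO4)CC[C@]2(C)O[Si](CC)(CC)CC)[C@@H]1C35OCOO5 | intermediate
17 | cyclobutanone (C2a ketone; C3 dioxolane; C6 triethylsilyl ether) | C1CC[C@]2([C@H]3C4(OCCO4)CC[C@]2(C)O[Si](CC)(CC)CC)[C@@H]1C3=O | intermediate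
18 | γ-lactone C10–O–C2a(=O)–C2 | C1CC[C@]2([C@H]3C4(OCCO4)CC[C@]2(C)O[Si](CC)(CC)CC)[C@@H]1OC3=O | intermediate
19 | lactol of 18 (anomers at C2a) | C1CC[C@]2([C@H]3C4(OCCO4)CC[C@]2(C)O[Si](CC)(CC)CC)[C@@H]1OC3O | intermediate
20 | hydroxy enoate (C2 (E)-CH=CH–CO2Et; C10-OH) | C1CC[C@]2([C@H](/C=C/C(=O)OCC)C3(OCCO3)CC[C@]2(C)O[Si](CC)(CC)CC)[C@@H]1O | intermediate
21 | saturated ester (C2 CH2CH2CO2Et; C10-OH) | C1CC[C@]2([C@H](CCC(=O)OCC)C3(OCCO3)CC[C@]2(C)O[Si](CC)(CC)CC)[C@@H]1O | intermediate
22 | diol (C2 3-hydroxypropyl; C10-OH) | C1CC[C@]2([C@H](CCCO)C3(OCCO3)CC[C@]2(C)O[Si](CC)(CC)CC)[C@@H]1O | intermediate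
23 | arm tert-butyldiphenylsilyl ether (C10-OH free) | C1CC[C@]2([C@H](CCCO[Si](c3ccccc3)(c3ccccc3)C(C)(C)C)C4(OCCO4)CC[C@]2(C)O[Si](CC)(CC)CC)[C@@H]1O | intermediate
24 | C10 2-(diethoxyphosphoryl)acetate | C1CC[C@]2([C@H](CCCO[Si](c3ccccc3)(c3ccccc3)C(C)(C)C)C4(OCCO4)CC[C@]2(C)O[Si](CC)(CC)CC)[C@@H]1OC(=O)CP(=O)(OCC)OCC | intermediate
25 | C10 2-diazo-2-(diethoxyphosphoryl)acetate | C1CC[C@]2([C@H](CCCO[Si](c3ccccc3)(c3ccccc3)C(C)(C)C)C4(OCCO4)CC[C@]2(C)O[Si](CC)(CC)CC)[C@@H]1OC(=O)C(=[N+]=[N-])P(=O)(OCC)OCC | intermediate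
26 | cis-fused α-(diethoxyphosphoryl)-γ-lactone at C9–C10 (epimers at C11) | CCOP(=O)(OCC)C5[C@@H]1CC[C@]2([C@H](CCCO[Si](c3ccccc3)(c3ccccc3)C(C)(C)C)C4(OCCO4)CC[C@]2(C)O[Si](CC)(CC)CC)[C@@H]1OC5=O | intermediate
27 | C3 ketone of 26 | CCOP(=O)(OCC)C5[C@@H]1CC[C@]2([C@H](CCCO[Si](c3ccccc3)(c3ccccc3)C(C)(C)C)C(=O)CC[C@]2(C)O[Si](CC)(CC)CC)[C@@H]1OC5=O | intermediate
28 | lithium enolate of the phosphonolactone of 27 | CCOP(=O)(OCC)C=5[C@@H]1CC[C@]2([C@H](CCCO[Si](c3ccccc3)(c3ccccc3)C(C)(C)C)C(=O)CC[C@]2(C)O[Si](CC)(CC)CC)[C@@H]1OC5[O-].[Li+] | intermediate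
29 | C3 isopropenyl carbinol (C3 and C11 not defined) | CCOP(=O)(OCC)C5[C@@H]1CC[C@]2([C@H](CCCO[Si](c3ccccc3)(c3ccccc3)C(C)(C)C)C(O)(C(C)=C)CC[C@]2(C)O[Si](CC)(CC)CC)[C@@H]1OC5=O | intermediate
30 | α-methylene-γ-lactone with C3 isopropenyl carbinol | C=C5[C@@H]1CC[C@]2([C@H](CCCO[Si](c3ccccc3)(c3ccccc3)C(C)(C)C)C(O)(C(C)=C)CC[C@]2(C)O[Si](CC)(CC)CC)[C@@H]1OC5=O | intermediate
31 | enal (C3=(Z)-C(CH3)CHO) with α-methylene lactone | C=C5[C@@H]1CC[C@]2([C@H](CCCO[Si](c3ccccc3)(c3ccccc3)C(C)(C)C)/C(=C(/C)C=O)CC[C@]2(C)O[Si](CC)(CC)CC)[C@@H]1OC5=O | intermediate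
32 | lactol (anomers at C12) with C3=(Z)-C(CH3)CH2OH | C=C5[C@@H]1CC[C@]2([C@H](CCCO[Si](c3ccccc3)(c3ccccc3)C(C)(C)C)/C(=C(/C)CO)CC[C@]2(C)O[Si](CC)(CC)CC)[C@@H]1OC5O | intermediate
33 | (E)-dienyl pinacol boronate (C10-OH; allylic alcohol) | C=C(/C=C/B3OC(C)(C)C(C)(C)O3)[C@@H]1CC[C@]2([C@H](CCCO[Si](c4ccccc4)(c4ccccc4)C(C)(C)C)/C(=C(/C)CO)CC[C@]2(C)O[Si](CC)(CC)CC)[C@@H]1O | intermediate
34 | prop-2-yn-1-ol | C#CCO | starting material
35 | 5-bromo-2-methylpent-2-ene | CC(C)=CCCBr | starting material
36 | (4-methylpent-3-en-1-yl)magnesium bromide | CC(C)=CCC[Mg]Br | intermediate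
37 | (Z)-alkenylmagnesium alkoxide from carbomagnesiation | Br[Mg]/C=C(/CCC=C(C)C)CO[Mg]Br | intermediate
38 | (Z)-3-iodo-2-(4-methylpent-3-en-1-yl)prop-2-en-1-ol | I/C=C(/CCC=C(C)C)CO | intermediate
39 | (Z)-3-iodo-2-(4-methylpent-3-en-1-yl)prop-2-en-1-yl acetate | I/C=C(/CCC=C(C)C)COC(C)=O | intermediate
40 | coupled triene (C10-OH; C3=(Z)-C(CH3)CH2OH; both silyl ethers) | C=C(/C=C/C=C(/CCC=C(C)C)COC(C)=O)[C@@H]1CC[C@]2([C@H](CCCO[Si](c3ccccc3)(c3ccccc3)C(C)(C)C)/C(=C(/C)CO)CC[C@]2(C)O[Si](CC)(CC)CC)[C@@H]1O | intermediate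
41 | bis-silyl ether of the target | C=C(/C=C/C=C(/CCC=C(C)C)COC(C)=O)[C@@H]1CC[C@]2([C@H](CCCO[Si](c3ccccc3)(c3ccccc3)C(C)(C)C)/C(=C(/C)C=O)CC[C@]2(C)O[Si](CC)(CC)CC)[C@@H]1O | intermediate
42 | CNP0205332.1 | C=C(/C=C/C=C(/CCC=C(C)C)COC(C)=O)[C@@H]1CC[C@]2([C@H](CCCO)/C(=C(/C)C=O)CC[C@]2(C)O)[C@@H]1O | target

**Step count and risks**
Total: 28 steps (25 in the main sequence, 1 for the allene tether, 2 for the side-chain iodide). Longest linear sequence: 25 steps (1 → 42 through steps 1, 2, 4–23 and 26–28).

The three steps most likely to fail: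

Step 5. The methyl and hydroxyl groups at C6 may not differ enough to steer the C1–C10 bond to one face, so that the C1/C2/C10 diastereomer forms alongside, and some 1,6-closure may compete. The fallback sets out from 1 and returns at 15; it lets a single pseudoaxial silyloxy group at C6 steer the cycloaddition and builds the methyl carbinol afterwards.
- α′-Acetoxylation of 1 with Mn(OAc)3 (benzene, reflux) would give racemic 6-acetoxy-3-ethoxycyclohex-2-en-1-one F1.
- Lipase-mediated hydrolysis (kinetic resolution) would give (R)-3-ethoxy-6-hydroxycyclohex-2-en-1-one F2.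
- Silylation (t-BuMe2SiCl, imidazole) would give (R)-6-(tert-butyldimethylsilyloxy)-3-ethoxycyclohex-2-en-1-one F3.
- Addition of Grignard reagent 10 and acidic work-up would give (R)-4-(tert-butyldimethylsilyloxy)-3-(hexa-4,5-dien-1-yl)cyclohex-2-en-1-one F4.
- Irradiation as in step 5 should give, by addition anti to the silyloxy group, the C6 silyloxy photoadduct F5.
- Dioxolanation as in step 7 would give the C3 ketal F6, and Bu4NF the C6 secondary alcohol F7.
- Dess–Martin oxidation would give the C6 ketone F8.
- CH3MgBr/CeCl3 is expected to enter from the upper face, away from the cyclobutane, and give the C6 tertiary methyl carbinol F9.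
- Silylation as in step 6 gives 15.

Step 17. The carbene may be diverted to 1,6-insertion at C2–H or C7–H, to β-lactone formation at C10–H, to ylide formation with a ketal oxygen, or to dimerisation. The fallback sets out from 23 and returns at 26; it uses an acceptor-only carbene under a carboxamidate catalyst, which has a strong preference for 1,5-insertion cis to oxygen in cyclopentyl esters, and brings in phosphorus afterwards.
- Acylation of 23 with bromoacetyl bromide (pyridine) would give the C10 bromoacetate F12.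
- N,N′-ditosylhydrazine and DBU would give the C10 diazoacetate F13.
- Rh2(cap)4 (dirhodium tetrakis(caprolactamate)) in CH2Cl2 would give the cis-fused γ-lactone F14.
- LiN(i-Pr)2 followed by ClP(O)(OEt)2 would give the ketene acetal phosphate F15 (not isolated).
- A second portion of LiN(i-Pr)2 should move phosphorus from oxygen to carbon (1,3-shift) and give 26.

Step 9. Migration of C2 may compete with migration of C10, since both are ring-fusion methines, and would give the regioisomeric lactone. The fallback sets out from 14 and returns at 18; it runs the oxidation on a substrate in which C2 lies between two carbonyl groups and cannot migrate.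
- Ozonolysis of 14 (O3, CH2Cl2, −78 °C; PPh3) would give the 1,3-diketone F10 (C3 and C2a ketones), handled without nucleophiles.
- Buffered m-CPBA would give the keto lactone F11.
- Dioxolanation of the C3 ketone as in step 7 gives 18.

**Further compounds**
F1 | step 5 | rac-6-acetoxy-3-ethoxycyclohex-2-en-1-one | CCOC1=CC(=O)C(OC(C)=O)CC1
F2 | step 5 | (R)-3-ethoxy-6-hydroxycyclohex-2-en-1-one | CCOC1=CC(=O)[C@H](O)CC1
F3 | step 5 | (R)-6-(tert-butyldimethylsilyloxy)-3-ethoxycyclohex-2-en-1-one | CCOC1=CC(=O)[C@H](O[Si](C)(C)C(C)(C)C)CC1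
F4 | step 5 | (R)-4-(tert-butyldimethylsilyloxy)-3-(hexa-4,5-dien-1-yl)cyclohex-2-en-1-one | C=C=CCCCC1=CC(=O)CC[C@H]1O[Si](C)(C)C(C)(C)C
F5 | step 5 | C6 silyloxy photoadduct (C10 anti to the C6 oxygen) | C1CC[C@]2([C@H]3C(=O)CC[C@H]2O[Si](C)(C)C(C)(C)C)[C@@H]1C3=C
F6 | step 5 | C3 ethylene ketal of F5 | C1CC[C@]2([C@H]3C4(OCCO4)CC[C@H]2O[Si](C)(C)C(C)(C)C)[C@@H]1C3=C
F7 | step 5 | C6 secondary alcohol | C1CC[C@]2([C@H]3C4(OCCO4)CC[C@H]2O)[C@@H]1C3=C
F8 | step 5 | C6 ketone | C1CC[C@]2([C@H]3C4(OCCO4)CCC2=O)[C@@H]1C3=C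
F9 | step 5 | C6 tertiary methyl carbinol (15 without the silyl group) | C1CC[C@]2([C@H]3C4(OCCO4)CC[C@]2(C)O)[C@@H]1C3=C
F10 | step 9 | 1,3-diketone (C3 and C2a ketones; C6 triethylsilyl ether) | C1CC[C@]2([C@H]3C(=O)CC[C@]2(C)O[Si](CC)(CC)CC)[C@@H]1C3=O
F11 | step 9 | keto lactone (C3 ketone; lactone C10–O–C2a(=O)–C2) | C1CC[C@]2([C@H]3C(=O)CC[C@]2(C)O[Si](CC)(CC)CC)[C@@H]1OC3=O
F12 | step 17 | C10 bromoacetate | C1CC[C@]2([C@H](CCCO[Si](c3ccccc3)(c3ccccc3)C(C)(C)C)C4(OCCO4)CC[C@]2(C)O[Si](CC)(CC)CC)[C@@H]1OC(=O)CBr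
F13 | step 17 | C10 diazoacetate | C1CC[C@]2([C@H](CCCO[Si](c3ccccc3)(c3ccccc3)C(C)(C)C)C4(OCCO4)CC[C@]2(C)O[Si](CC)(CC)CC)[C@@H]1OC(=O)C=[N+]=[N-]
F14 | step 17 | cis-fused γ-lactone at C9–C10 (no phosphonate) | C5[C@@H]1CC[C@]2([C@H](CCCO[Si](c3ccccc3)(c3ccccc3)C(C)(C)C)C4(OCCO4)CC[C@]2(C)O[Si](CC)(CC)CC)[C@@H]1OC5=O
F15 | step 17 | ketene acetal diethyl phosphate of F14 | C=5[C@@H]1CC[C@]2([C@H](CCCO[Si](c3ccccc3)(c3ccccc3)C(C)(C)C)C4(OCCO4)CC[C@]2(C)O[Si](CC)(CC)CC)[C@@H]1OC5OP(=O)(OCC)OCC
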